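The synthesis is built on cutting the bond between C2 of the pyranone ring (ring C) and the first CH2 of the icosyl chain. The feature exploited is the vinylogous ester O1–C2=C3–C4=O. Silylation of the C4 carbonyl oxygen turns ring C into an aromatic 4-silyloxybenzopyrylium cation whose oxygen-flanked, unsubstituted C2 is strongly electrophilic. In one operation a copper-catalysed icosyl Grignard addition joins the whole C20 chain to the finished, fully substituted bicycle. It leaves a 4-silyloxy-2H-chromene, whose partly saturated ring C is re-aromatized by hydride abstraction in the last step. The precursor is C2-unsubstituted 5,7-bis(silyloxy)-6,8-dimethylchromone, made from symmetric 3,5-dimethylphloroacetophenone.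

Key step: step 4

Assumption: compound 9 forms as a racemate at C2. This centre becomes trigonal again in step 5, and the target has no stereocentre.

Step 1
Reactants: 1 2',4',6'-trihydroxyacetophenone
Product: 2 2',4',6'-trihydroxy-3',5'-dimethylacetophenone
Conditions: MeI (2.1 equiv), NaOMe (2.1 equiv), MeOH, 0 °C to reflux; dilute HCl work-up
Reagents that add atoms: iodomethane CI
Why: Base-mediated C-methylation of the ambident phloroglucinolate in a protic solvent should occur at the only two free ring carbons C3' and C5', and two equivalents of base and MeI limit geminal over-methylation.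

Step 2
Reactants: 2 2',4',6'-trihydroxy-3',5'-dimethylacetophenone
Product: 4 5,7-dihydroxy-6,8-dimethyl-4H-chromen-4-one, via 4-ethoxybenzopyrylium perchlorate 3 (not isolated)
Conditions: HC(OEt)3 (excess), 70% aq HClO4 (1.1 equiv), rt; Et2O (salt kept solvent-moist); then H2O, 90 °C
Reagents that add atoms: triethyl orthoformate CCOC(OCC)OCC; water O
Why: Acid-promoted orthoformate condensation at the acetyl CH3 and ring closure through an ortho hydroxyl (chromone synthesis through a 4-alkoxybenzopyrylium salt, then hydrolysis) should give a single chromone, because the two ortho hydroxyls of 2 are equivalent and ring A has no free carbon to be formylated.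

Step 3
Reactants: 4 5,7-dihydroxy-6,8-dimethyl-4H-chromen-4-one
Product: 5 5,7-bis(tert-butyldimethylsilyloxy)-6,8-dimethyl-4H-chromen-4-one
Conditions: TBSOTf (2.4 equiv), 2,6-lutidine (3 equiv), CH2Cl2, 0 °C to rt; aq NaHCO3
Reagents that add atoms: tert-butyldimethylsilyl triflate CC(C)(C)[Si](C)(C)OS(=O)(=O)C(F)(F)F
Why: O-silylation with a silyl triflate and a hindered pyridine base is strong enough for the hydrogen-bonded 5-OH and the doubly flanked 7-OH, and any silylation at the carbonyl oxygen is reversed in the bicarbonate work-up.

Step 4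
Reactants: 5 5,7-bis(tert-butyldimethylsilyloxy)-6,8-dimethyl-4H-chromen-4-one, 6 1-bromoicosane
Product: 9 5,7-bis(tert-butyldimethylsilyloxy)-2-icosyl-6,8-dimethyl-4-(trimethylsilyloxy)-2H-chromene (racemic), via icosylmagnesium bromide 7 (not isolated), via 4-silyloxybenzopyrylium triflate 8 (not isolated)
Conditions: flask A: 6 (1.3 equiv), Mg turnings, THF, 45 °C; flask B: 5, TMSOTf (1.15 equiv), CH2Cl2, rt, 1 h; then CuBr·SMe2 (20 mol %), warm solution A into B at −78 °C, to −20 °C; cold aq NaHCO3, hexane, crude product used directly
Reagents that add atoms: trimethylsilyl triflate C[Si](C)(C)OS(=O)(=O)C(F)(F)F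
Why: TMSOTf silylates the C4 carbonyl oxygen of 5 and so converts the cross-conjugated pyranone ring C into the aromatic benzopyrylium cation 8; the icosylcopper species formed from 7 and monovalent copper then transfers its primary alkyl group to C2, and the charge collapses to the neutral silyl enol ether 9. The closest known reaction type is the addition of Grignard, organocopper and organozinc reagents to 4-silyloxybenzopyrylium and 4-silyloxyquinolinium triflates, the cationic variant of the silyl-assisted copper-catalysed conjugate addition to chromones. No ring is closed. The new stereocentre C2 forms as a racemate without any control element, which is harmless because step 5 makes C2 trigonal again. The step needs attack at C2 and not at C4 or at silicon: C4 carries the donor OTMS group and is screened by the peri 5-OTBS group, C2 is an unhindered CH next to O1, and the soft copper reagent spares silicon. The cationic activation is needed because the 5,7-dioxygenated ring A makes neutral 5 a poor Michael acceptor, and both phenols are masked so that no Grignard reagent is lost to protons.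

Step 5
Reactants: 9 5,7-bis(tert-butyldimethylsilyloxy)-2-icosyl-6,8-dimethyl-4-(trimethylsilyloxy)-2H-chromene
Product: 11 5,7-dihydroxy-2-icosyl-6,8-dimethyl-4H-chromen-4-one (CNP0238051.0), via bis-TBS chromone 10 (not isolated)
Conditions: DDQ (1.0 equiv), 2,4,6-collidine (1.5 equiv), CH2Cl2, 0 °C; then Et3N·3HF (1.5 equiv), THF, rt
Reagents that add atoms: none
Why: DDQ dehydrogenation of a silyl enol ether should proceed by hydride abstraction from C2–H, which is activated by O1 and the enol ether and gives back an aromatic benzopyrylium that loses its TMS group to the chromone, after which fluoride cleaves the two aryl TBS ethers.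

Compound list
1 | 2',4',6'-trihydroxyacetophenone | CC(=O)c1c(O)cc(O)cc1O | starting material
2 | 2',4',6'-trihydroxy-3',5'-dimethylacetophenone | CC(=O)c1c(O)c(C)c(O)c(C)c1O | intermediate
3 | 4-ethoxy-5,7-dihydroxy-6,8-dimethylbenzopyrylium perchlorate (not isolated) | CCOc1cc[o+]c2c(C)c(O)c(C)c(O)c12.[O-]Cl(=O)(=O)=O | intermediate
4 | 5,7-dihydroxy-6,8-dimethyl-4H-chromen-4-one | O=c1ccoc2c(C)c(O)c(C)c(O)c12 | intermediate
5 | 5,7-bis(tert-butyldimethylsilyloxy)-6,8-dimethyl-4H-chromen-4-one | O=c1ccoc2c(C)c(O[Si](C)(C)C(C)(C)C)c(C)c(O[Si](C)(C)C(C)(C)C)c12 | intermediate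
6 | 1-bromoicosane | CCCCCCCCCCCCCCCCCCCCBr | starting material
7 | icosylmagnesium bromide (not isolated) | CCCCCCCCCCCCCCCCCCCC[Mg]Br | intermediate
8 | 5,7-bis(tert-butyldimethylsilyloxy)-6,8-dimethyl-4-(trimethylsilyloxy)benzopyrylium triflate (not isolated) | C[Si](C)(C)Oc1cc[o+]c2c(C)c(O[Si](C)(C)C(C)(C)C)c(C)c(O[Si](C)(C)C(C)(C)C)c12.[O-]S(=O)(=O)C(F)(F)F | intermediate
9 | 5,7-bis(tert-butyldimethylsilyloxy)-2-icosyl-6,8-dimethyl-4-(trimethylsilyloxy)-2H-chromene, racemic at C2 | CCCCCCCCCCCCCCCCCCCCC1C=C(O[Si](C)(C)C)c2c(O[Si](C)(C)C(C)(C)C)c(C)c(O[Si](C)(C)C(C)(C)C)c(C)c2O1 | intermediate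
10 | 5,7-bis(tert-butyldimethylsilyloxy)-2-icosyl-6,8-dimethyl-4H-chromen-4-one (not isolated) | CCCCCCCCCCCCCCCCCCCCc1cc(=O)c2c(O[Si](C)(C)C(C)(C)C)c(C)c(O[Si](C)(C)C(C)(C)C)c(C)c2o1 | intermediate
11 | 5,7-dihydroxy-2-icosyl-6,8-dimethyl-4H-chromen-4-one | CCCCCCCCCCCCCCCCCCCCc1cc(=O)c2c(O)c(C)c(O)c(C)c2o1 | target

Total step count: 5. Longest linear sequence: 5 steps (1 to 2 to 4 to 5 to 9 to 11); 6 enters in step 4.

Steps most likely to fail

1. Step 4.
- What may go wrong: electron transfer from the organometallic reagent to the cation may lead to radical dimerisation. The Grignard reagent may attack the O4 silicon and return the neutral chromone. Peri crowding between O4 and the 5-OTBS group may leave cation formation incomplete.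
- Fallback: it sets out from 5 and comes back at 10, and it forms the same bond at the chromone oxidation level by cross-coupling.
- Deprotonation of 5 at C2 (LiTMP, THF, −78 °C) should give the 2-lithiochromone F1. An iodine quench should then give the 2-iodochromone F2.
- Zinc insertion into 6 (Zn dust, LiCl, THF, 50 °C) should give icosylzinc bromide F3.
- Negishi coupling of F2 and F3 (PdCl2(dppf), THF, 50 °C) should give 10. The fluoride treatment of step 5 then desilylates it.

2. Step 1.
- What may go wrong: alkylation may run on past the dimethyl stage, with dearomatisation to geminal dimethyl cyclohexadienones, and O-methylation may compete.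
- Fallback: it sets out from 1 and comes back at 2.
- A double Mannich reaction (aq CH2O, Me2NH, EtOH, rt) should give the bis(dimethylaminomethyl) ketone F4. Each ring carbon can react only once here.
- Hydrogenolysis of both benzylic C–N bonds (H2, Pd/C, EtOH, 60 °C) should then give 2.

3. Step 5.
- What may go wrong: the TMS enol ether may hydrolyse before it is oxidised, or oxidation may start at the benzylic methyl groups of the electron-rich ring A.
- Fallback: it sets out from 9 and comes back at 10, and it replaces hydride abstraction by halogenation and elimination.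
- NBS (THF, −78 °C) should brominate the enol ether at C3 to give the 3-bromochromanone F5 as a mixture of diastereomers.
- DBU (toluene, rt) should eliminate HBr across C2–C3 to give 10.

Further compounds
F1 | step 4 | 5,7-bis(tert-butyldimethylsilyloxy)-2-lithio-6,8-dimethyl-4H-chromen-4-one | [Li]c1cc(=O)c2c(O[Si](C)(C)C(C)(C)C)c(C)c(O[Si](C)(C)C(C)(C)C)c(C)c2o1
F2 | step 4 | 5,7-bis(tert-butyldimethylsilyloxy)-2-iodo-6,8-dimethyl-4H-chromen-4-one | Ic1cc(=O)c2c(O[Si](C)(C)C(C)(C)C)c(C)c(O[Si](C)(C)C(C)(C)C)c(C)c2o1
F3 | step 4 | icosylzinc bromide | CCCCCCCCCCCCCCCCCCCC[Zn]Br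
F4 | step 1 | 1-[3,5-bis(dimethylaminomethyl)-2,4,6-trihydroxyphenyl]ethanone | CC(=O)c1c(O)c(CN(C)C)c(O)c(CN(C)C)c1O
F5 | step 5 | 3-bromo-5,7-bis(tert-butyldimethylsilyloxy)-2-icosyl-6,8-dimethylchroman-4-one (racemic, mixture of diastereomers) | CCCCCCCCCCCCCCCCCCCCC1Oc2c(C)c(O[Si](C)(C)C(C)(C)C)c(C)c(O[Si](C)(C)C(C)(C)C)c2C(=O)C1Br
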